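**Retrosynthetic overview**
- Target ⇐ neutral hydrogenolysis of one aryl benzyl ether and an (S)-1-phenylethyl lactol acetal (lactol configuration retained) ⇐ hydride reduction of two formyl groups ⇐ separable diastereomeric acetals of the racemic lactol.
- Central dioxepinone ring: lactone by carbodiimide closure of a 2-(2-hydroxyaryloxy)benzoic acid; diaryl ether by SNAr of a ring-B phenol on a ring-A aryl fluoride flanked by ester and formyl groups.
- Ring B (lactol carried as a 3-methoxyphthalide) ⇐ ethyl orsellinate by Elbs hydroxylation, benzylic dibromination/hydrolysis and ortho-formylation.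
- Key C–C bond: the orsellinate ring ⇐ intermolecular Michael addition of ethyl acetoacetate to ethyl crotonate, then Dieckmann (Claisen) closure and aromatisation.
- Ring A ⇐ 3,5-difluorotoluene. Ring order: ring B carbocycle → ring B lactol-lactone → (ring A from the arene) → dioxepinone (ether bond, then lactone).

Assumption: the only stereocentre (lactol C1, (S) in the given SMILES) is a hemiacetal that can racemise by ring–chain tautomerism in protic, acidic or basic media, so it is set as a separable acetal, unmasked last under neutral conditions, and 28 is kept cold in aprotic solvent.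

Phthalide numbering below: phthalide = 2-benzofuran-1(3H)-one, C1 = C=O, C3 = acetal carbon.

**Step 1**
Reactants: 1 ethyl acetoacetate; 2 ethyl (E)-but-2-enoate (ethyl crotonate)
Product: 4 ethyl 6-methyl-2,4-dioxocyclohexane-1-carboxylate, via Michael adduct 3 (not isolated)
Conditions: NaOEt (1.05 equiv), EtOH, reflux, 3 h; then aq. HCl, 0 °C
Reagents that add atoms: none
Why: Intermolecular Michael addition of the acetoacetate enolate to the crotonate joins the two fragments, and the acetyl methyl then closes the ring by Dieckmann (intramolecular Claisen) condensation, driven by the stable dione enolate; the two stereocentres are formed as a mixture and are erased in step 2.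

**Step 2**
Reactants: 4 ethyl 6-methyl-2,4-dioxocyclohexane-1-carboxylate
Product: 5 ethyl 3,5-dibromo-2,4-dihydroxy-6-methylbenzoate
Conditions: Br2 (3.05 equiv), AcOH, 20 → 60 °C
Reagents that add atoms: bromine, BrBr
Why: Bromination–dehydrobromination aromatises the cyclohexanedione and the resorcinol formed is brominated at both free ring positions, which gives one crystalline product.

**Step 3**
Reactants: 5 ethyl 3,5-dibromo-2,4-dihydroxy-6-methylbenzoate
Product: 6 ethyl 2,4-dihydroxy-6-methylbenzoate (ethyl orsellinate)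
Conditions: H2 (1 atm), 10% Pd/C, NaOAc (2.2 equiv), EtOH, rt
Reagents that add atoms: none
Why: Catalytic hydrogenolysis removes both aryl bromides while the ester and phenols are inert.

**Step 4**
Reactants: 6 ethyl 2,4-dihydroxy-6-methylbenzoate
Product: 8 ethyl 2,4,5-trihydroxy-6-methylbenzoate, via aryl potassium sulfate 7 (not isolated)
Conditions: K2S2O8 (1.1 equiv), 2 M aq. NaOH, 5 → 20 °C, 24 h; then conc. HCl, 90 °C, 1 h, N2
Reagents that add atoms: potassium peroxodisulfate, [K+].[K+].[O-]S(=O)(=O)OOS(=O)(=O)[O-]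
Why: Elbs persulfate oxidation attacks para to the 2-phenoxide (C5, the only free para position) and acid hydrolysis of the aryl sulfate frees the new phenol; the hindered ester survives.

**Step 5**
Reactants: 8 ethyl 2,4,5-trihydroxy-6-methylbenzoate
Product: 9 ethyl 2,4,5-triacetoxy-6-methylbenzoate
Conditions: Ac2O (4 equiv), pyridine, DMAP (5 mol%), rt
Reagents that add atoms: acetic anhydride, CC(=O)OC(C)=O
Why: Peracetylation protects the air-sensitive hydroxyquinol and deactivates the ring so that radical bromination in step 6 goes to the methyl group.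

**Step 6**
Reactants: 9 ethyl 2,4,5-triacetoxy-6-methylbenzoate
Product: 11 ethyl 2,4,5-triacetoxy-6-(dibromomethyl)benzoate, via benzylic monobromide 10 (not isolated)
Conditions: NBS (2.3 equiv), AIBN (5 mol%), PhCF3, reflux, visible light
Reagents that add atoms: N-bromosuccinimide, BrN1C(=O)CCC1=O
Why: Wohl–Ziegler bromination has only one benzylic site to attack and excess NBS takes it to the gem-dibromide, the aldehyde oxidation level needed for the lactol.

**Step 7**
Reactants: 11 ethyl 2,4,5-triacetoxy-6-(dibromomethyl)benzoate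
Product: 12 rac-3,4,5,7-tetrahydroxyphthalide
Conditions: 2 M aq. HCl/1,4-dioxane (1:1), reflux, Ar
Reagents that add atoms: water, O
Why: Hydrolysis of the gem-dibromide with participation of the ortho ester gives the 2-formylbenzoic acid, which closes to the hydroxyphthalide (racemic lactol) while the aryl acetates are cleaved.

**Step 8**
Reactants: 12 rac-3,4,5,7-tetrahydroxyphthalide
Product: 13 rac-4,5,7-trihydroxy-3-methoxyphthalide
Conditions: MeOH, H2SO4 (cat.), reflux, Ar
Reagents that add atoms: methanol, CO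
Why: Acid-catalysed pseudo-esterification of a hydroxyphthalide masks the lactol as a base-stable methyl acylal (racemic) and leaves the phenols free.

**Step 9**
Reactants: 13 rac-4,5,7-trihydroxy-3-methoxyphthalide
Product: 14 rac-4,7-dihydroxy-3-methoxy-5-(4-methoxybenzyloxy)phthalide
Conditions: PMBCl (1.05 equiv), K2CO3 (1.1 equiv), Bu4NI (5 mol%), DMF, 0 °C → rt, Ar
Reagents that add atoms: 4-methoxybenzyl chloride, COc1ccc(CCl)cc1
Why: Williamson etherification with one equivalent of base alkylates the most acidic phenol, the 5-OH para to the lactone carbonyl, as in selective para-O-alkylation of 3,4-dihydroxy- and 2,4-dihydroxybenzoates.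

**Step 10**
Reactants: 14 rac-4,7-dihydroxy-3-methoxy-5-(4-methoxybenzyloxy)phthalide
Product: 15 rac-6-formyl-4,7-dihydroxy-3-methoxy-5-(4-methoxybenzyloxy)phthalide
Conditions: MgCl2 (3 equiv), Et3N (6 equiv), (CH2O)n (8 equiv), MeCN, reflux, Ar; 1 M HCl work-up
Reagents that add atoms: paraformaldehyde (formaldehyde), C=O
Why: Casnati–Skattebøl magnesium-phenoxide ortho-formylation delivers formaldehyde ortho to the 7-OH, and C6 is the only free ring position.

**Step 11**
Reactants: 16 3,5-difluorotoluene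
Product: 18 2,6-difluoro-4-methylbenzaldehyde, via aryllithium 17 (not isolated)
Conditions: n-BuLi (1.05 equiv), THF, −78 °C, 1 h; DMF (1.5 equiv), −78 → 0 °C; aq. HCl
Reagents that add atoms: N,N-dimethylformamide, CN(C)C=O
Why: Directed ortho-lithiation removes the most acidic proton, between the two fluorines, and DMF formylates the aryllithium.

**Step 12**
Reactants: 18 2,6-difluoro-4-methylbenzaldehyde
Product: 19 2-(benzyloxy)-6-fluoro-4-methylbenzaldehyde
Conditions: BnOH (1.0 equiv), NaH (1.05 equiv), THF, −20 → 0 °C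
Reagents that add atoms: benzyl alcohol, OCc1ccccc1
Why: SNAr ortho to the aldehyde on a symmetrical substrate has no regiochemical issue, and the new alkoxy group deactivates the ring against a second substitution.

**Step 13**
Reactants: 19 2-(benzyloxy)-6-fluoro-4-methylbenzaldehyde
Product: 20 6-(benzyloxy)-3-bromo-2-fluoro-4-methylbenzaldehyde
Conditions: NBS (1.05 equiv), TFA (10 mol%), MeCN, rt, dark
Reagents that add atoms: N-bromosuccinimide, BrN1C(=O)CCC1=O
Why: Electrophilic aromatic bromination goes para to the benzyloxy group (between F and CH3), as in 3-fluoroanisole, the other free position being ortho to OBn and more hindered.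

**Step 14**
Reactants: 20 6-(benzyloxy)-3-bromo-2-fluoro-4-methylbenzaldehyde
Product: 21 4-methoxybenzyl 4-(benzyloxy)-2-fluoro-3-formyl-6-methylbenzoate
Conditions: CO (1 atm), Pd(OAc)2 (3 mol%), Xantphos (6 mol%), 4-methoxybenzyl alcohol (1.3 equiv), Et3N (3 equiv), toluene, 80 °C
Reagents that add atoms: carbon monoxide, [C-]#[O+]; 4-methoxybenzyl alcohol, COc1ccc(CO)cc1
Why: Palladium-catalysed alkoxycarbonylation of the aryl bromide tolerates the aldehyde and the aryl fluoride and installs an acid-labile ester directly.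

**Step 15**
Reactants: 15 rac-6-formyl-4,7-dihydroxy-3-methoxy-5-(4-methoxybenzyloxy)phthalide; 21 4-methoxybenzyl 4-(benzyloxy)-2-fluoro-3-formyl-6-methylbenzoate
Product: 22 rac-4-methoxybenzyl 4-(benzyloxy)-3-formyl-2-{[6-formyl-7-hydroxy-3-methoxy-5-(4-methoxybenzyloxy)-1-oxo-1,3-dihydro-2-benzofuran-4-yl]oxy}-6-methylbenzoate
Conditions: K2CO3 (2.5 equiv), DMF (degassed), 4 Å MS, 40 °C, Ar
Reagents that add atoms: none
Why: SNAr on a fluoride activated by an ortho ester and an ortho formyl group; the 4-phenoxide is the nucleophilic oxygen because the 7-phenoxide is chelated and conjugated to both flanking carbonyls.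

**Step 16**
Reactants: 22 the diaryl ether from step 15
Product: 23 rac-4-(benzyloxy)-3-formyl-2-[(6-formyl-5,7-dihydroxy-3-methoxy-1-oxo-1,3-dihydro-2-benzofuran-4-yl)oxy]-6-methylbenzoic acid
Conditions: TFA/CH2Cl2 (1:4), anisole (10 equiv), 0 °C → rt, 1 h
Reagents that add atoms: none
Why: Acidolysis removes the PMB ester and the PMB aryl ether through the 4-methoxybenzyl cation, which anisole traps, while the benzyl ether, the aldehydes and the acylal are stable to anhydrous TFA.

**Step 17**
Reactants: 23 the hydroxy acid from step 16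
Product: 24 rac-10-(benzyloxy)-4-hydroxy-1-methoxy-8-methyl-3,7-dioxo-1,3-dihydro-7H-isobenzofuro[4,5-b][1,4]benzodioxepine-5,11-dicarbaldehyde
Conditions: DCC (1.5 equiv), DMAP (10 mol%), CH2Cl2 (5 mM), 0 °C → rt
Reagents that add atoms: none
Why: Steglich-type carbodiimide lactonisation closes the seven-membered aryl ester (depsidone ring) onto the adjacent 5-OH, the doubly chelated 7-OH being unreactive.

**Step 18**
Reactants: 24 the depsidone methyl acylal from step 17
Product: 25 rac-10-(benzyloxy)-1,4-dihydroxy-8-methyl-3,7-dioxo-1,3-dihydro-7H-isobenzofuro[4,5-b][1,4]benzodioxepine-5,11-dicarbaldehyde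
Conditions: 2 M aq. HCl/THF (1:3), 55 °C
Reagents that add atoms: water, O
Why: Acid-catalysed acylal hydrolysis through the aryl-stabilised oxocarbenium ion frees the lactol (racemic) without opening the depsidone ester.

**Step 19**
Reactants: 25 the racemic lactol from step 18
Product: 26 (1S)-10-(benzyloxy)-4-hydroxy-8-methyl-3,7-dioxo-1-[(1S)-1-phenylethoxy]-1,3-dihydro-7H-isobenzofuro[4,5-b][1,4]benzodioxepine-5,11-dicarbaldehyde
Conditions: (S)-1-phenylethanol (5 equiv), PPTS (20 mol%), benzene, reflux through 4 Å MS; SiO2 chromatography; fractions of the (1R) epimer put back under the same conditions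
Reagents that add atoms: (S)-1-phenylethanol, C[C@H](O)c1ccccc1
Why: Pseudo-ester (acetal) formation with the enantiopure alcohol gives the two C1 diastereomers, from which the (1S) isomer 26 is separated on silica while the (1R) epimer fractions are re-equilibrated at C1 through the oxocarbenium ion under the same conditions and separated again; the alcohol stereocentre is untouched because only its O–H bond reacts.

**Step 20**
Reactants: 26 the (1S)-acetal from step 19
Product: 27 (1S)-10-(benzyloxy)-4-hydroxy-5,11-bis(hydroxymethyl)-8-methyl-1-[(1S)-1-phenylethoxy]-1H-isobenzofuro[4,5-b][1,4]benzodioxepine-3,7-dione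
Conditions: NaBH4 (1.0 equiv), THF/EtOH (4:1), −20 °C, 20 min; AcOH quench
Reagents that add atoms: none
Why: Borohydride reduces the two aryl aldehydes far faster than the aryl ester or the acylal lactone at low temperature, and no stereocentre is touched.

**Step 21**
Reactants: 27 the diol from step 20
Product: 28 (1S)-1,4,10-trihydroxy-5,11-bis(hydroxymethyl)-8-methyl-1H-isobenzofuro[4,5-b][1,4]benzodioxepine-3,7-dione (target)
Conditions: H2 (1 atm), 10% Pd/C, EtOAc, 20 °C, stopped at full conversion; filtered and concentrated cold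
Reagents that add atoms: none
Why: Hydrogenolysis cleaves the PhCH2–O and PhCH(CH3)–O bonds and not the C1–O bonds, so the (1S) lactol configuration set in step 19 is retained, and the neutral aprotic medium avoids ring–chain racemisation.

**Compound list**
1 | ethyl acetoacetate | CCOC(=O)CC(C)=O | starting material
2 | ethyl (E)-but-2-enoate | C/C=C/C(=O)OCC | starting material
3 | diethyl 2-acetyl-3-methylpentanedioate (Michael adduct, stereoisomer mixture) | CCOC(=O)CC(C)C(C(C)=O)C(=O)OCC | intermediate (not isolated)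
4 | ethyl 6-methyl-2,4-dioxocyclohexane-1-carboxylate (stereoisomer mixture, lost in step 2) | CCOC(=O)C1C(C)CC(=O)CC1=O | intermediate
5 | ethyl 3,5-dibromo-2,4-dihydroxy-6-methylbenzoate | CCOC(=O)c1c(C)c(Br)c(O)c(Br)c1O | intermediate
6 | ethyl 2,4-dihydroxy-6-methylbenzoate | CCOC(=O)c1c(C)cc(O)cc1O | intermediate
7 | potassium 3-(ethoxycarbonyl)-4,6-dihydroxy-2-methylphenyl sulfate | CCOC(=O)c1c(C)c(OS(=O)(=O)[O-])c(O)cc1O.[K+] | intermediate (not isolated)
8 | ethyl 2,4,5-trihydroxy-6-methylbenzoate | CCOC(=O)c1c(C)c(O)c(O)cc1O | intermediate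
9 | ethyl 2,4,5-triacetoxy-6-methylbenzoate | CCOC(=O)c1c(C)c(OC(C)=O)c(OC(C)=O)cc1OC(C)=O | intermediate
10 | ethyl 2,4,5-triacetoxy-6-(bromomethyl)benzoate | CCOC(=O)c1c(CBr)c(OC(C)=O)c(OC(C)=O)cc1OC(C)=O | intermediate (not isolated)
11 | ethyl 2,4,5-triacetoxy-6-(dibromomethyl)benzoate | CCOC(=O)c1c(C(Br)Br)c(OC(C)=O)c(OC(C)=O)cc1OC(C)=O | intermediate
12 | rac-3,4,5,7-tetrahydroxyphthalide | OC1OC(=O)c2c(O)cc(O)c(O)c12 | intermediate
13 | rac-4,5,7-trihydroxy-3-methoxyphthalide | COC1OC(=O)c2c(O)cc(O)c(O)c12 | intermediate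
14 | rac-4,7-dihydroxy-3-methoxy-5-(4-methoxybenzyloxy)phthalide | COC1OC(=O)c2c(O)cc(OCc3ccc(OC)cc3)c(O)c12 | intermediate
15 | rac-6-formyl-4,7-dihydroxy-3-methoxy-5-(4-methoxybenzyloxy)phthalide | COC1OC(=O)c2c(O)c(C=O)c(OCc3ccc(OC)cc3)c(O)c12 | intermediate
16 | 3,5-difluorotoluene | Cc1cc(F)cc(F)c1 | starting material
17 | (2,6-difluoro-4-methylphenyl)lithium | [Li]c1c(F)cc(C)cc1F | intermediate (not isolated)
18 | 2,6-difluoro-4-methylbenzaldehyde | Cc1cc(F)c(C=O)c(F)c1 | intermediate
19 | 2-(benzyloxy)-6-fluoro-4-methylbenzaldehyde | Cc1cc(F)c(C=O)c(OCc2ccccc2)c1 | intermediate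
20 | 6-(benzyloxy)-3-bromo-2-fluoro-4-methylbenzaldehyde | Cc1cc(OCc2ccccc2)c(C=O)c(F)c1Br | intermediate
21 | 4-methoxybenzyl 4-(benzyloxy)-2-fluoro-3-formyl-6-methylbenzoate | COc1ccc(COC(=O)c2c(C)cc(OCc3ccccc3)c(C=O)c2F)cc1 | intermediate
22 | rac-4-methoxybenzyl 4-(benzyloxy)-3-formyl-2-{[6-formyl-7-hydroxy-3-methoxy-5-(4-methoxybenzyloxy)-1-oxo-1,3-dihydro-2-benzofuran-4-yl]oxy}-6-methylbenzoate | COc1ccc(COC(=O)c2c(C)cc(OCc3ccccc3)c(C=O)c2Oc2c(OCc3ccc(OC)cc3)c(C=O)c(O)c3c2C(OC)OC3=O)cc1 | intermediate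
23 | rac-4-(benzyloxy)-3-formyl-2-[(6-formyl-5,7-dihydroxy-3-methoxy-1-oxo-1,3-dihydro-2-benzofuran-4-yl)oxy]-6-methylbenzoic acid | Cc1cc(OCc2ccccc2)c(C=O)c(Oc2c(O)c(C=O)c(O)c3c2C(OC)OC3=O)c1C(=O)O | intermediate
24 | rac-10-(benzyloxy)-4-hydroxy-1-methoxy-8-methyl-3,7-dioxo-1,3-dihydro-7H-isobenzofuro[4,5-b][1,4]benzodioxepine-5,11-dicarbaldehyde | Cc1cc(OCc4ccccc4)c(C=O)c2c1C(=O)Oc1c(C=O)c(O)c3c(c1O2)C(OC)OC3=O | intermediate
25 | rac-10-(benzyloxy)-1,4-dihydroxy-8-methyl-3,7-dioxo-1,3-dihydro-7H-isobenzofuro[4,5-b][1,4]benzodioxepine-5,11-dicarbaldehyde | Cc1cc(OCc4ccccc4)c(C=O)c2c1C(=O)Oc1c(C=O)c(O)c3c(c1O2)C(O)OC3=O | intermediate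
26 | (1S)-10-(benzyloxy)-4-hydroxy-8-methyl-3,7-dioxo-1-[(1S)-1-phenylethoxy]-1,3-dihydro-7H-isobenzofuro[4,5-b][1,4]benzodioxepine-5,11-dicarbaldehyde | Cc1cc(OCc4ccccc4)c(C=O)c2c1C(=O)Oc1c(C=O)c(O)c3c(c1O2)[C@@H](O[C@@H](C)c1ccccc1)OC3=O | intermediate
27 | (1S)-10-(benzyloxy)-4-hydroxy-5,11-bis(hydroxymethyl)-8-methyl-1-[(1S)-1-phenylethoxy]-1H-isobenzofuro[4,5-b][1,4]benzodioxepine-3,7-dione | Cc1cc(OCc4ccccc4)c(CO)c2c1C(=O)Oc1c(CO)c(O)c3c(c1O2)[C@@H](O[C@@H](C)c1ccccc1)OC3=O | intermediate
28 | (1S)-1,4,10-trihydroxy-5,11-bis(hydroxymethyl)-8-methyl-1H-isobenzofuro[4,5-b][1,4]benzodioxepine-3,7-dione (CNP0155661.1) | Cc1cc(O)c(CO)c2c1C(=O)Oc1c(CO)c(O)c3c(c1O2)[C@@H](O)OC3=O | target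

**Totals**
Total steps: 21. Longest linear sequence: 17 (steps 1–10, then 15–21); the ring A branch is steps 11–14.

**Three steps most likely to fail**

Step 9 (mono-etherification of one of three phenols). If alkylation is not clean at the 5-OH, the fallback sets out from 13 and masks the 4,7-hydroquinone as a quinone so that only one hydroxyl is left. Oxidation of 13 with Ag2O in THF gives the hydroxy-p-quinone rac-5-hydroxy-3-methoxy-2-benzofuran-1,4,7(3H)-trione F1. O-alkylation of this vinylogous acid with PMBCl/Ag2O in CH2Cl2 gives rac-3-methoxy-5-(4-methoxybenzyloxy)-2-benzofuran-1,4,7(3H)-trione F2. Reduction with Na2S2O4 in EtOAc/water returns the hydroquinone, and the route is rejoined at 14.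

Step 15 (SNAr fragment union). The risks are arylation at the wrong oxygen, air oxidation of the hydroquinone dianion and lability of the acylal next to a phenoxide. The fallback sets out from 15 and leaves a single free phenol. Selective acetylation of the non-chelated 4-OH (Ac2O 1.05 equiv, pyridine, CH2Cl2, 0 °C) gives rac-6-formyl-7-hydroxy-3-methoxy-5-(4-methoxybenzyloxy)-1-oxo-1,3-dihydro-2-benzofuran-4-yl acetate F3. Mitsunobu etherification of the remaining acidic 7-OH (4-methoxybenzyl alcohol, PPh3, DIAD) gives rac-6-formyl-3-methoxy-5,7-bis(4-methoxybenzyloxy)-1-oxo-1,3-dihydro-2-benzofuran-4-yl acetate F4. Brief K2CO3/MeOH at 0 °C removes the acetate to give rac-6-formyl-4-hydroxy-3-methoxy-5,7-bis(4-methoxybenzyloxy)phthalide F5. SNAr of F5 with 21 (K2CO3, DMF) gives the tris-PMB diaryl ether rac-4-methoxybenzyl 4-(benzyloxy)-3-formyl-2-{[6-formyl-3-methoxy-5,7-bis(4-methoxybenzyloxy)-1-oxo-1,3-dihydro-2-benzofuran-4-yl]oxy}-6-methylbenzoate F6. TFA/anisole removes all three PMB groups, and the route is rejoined at 23.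

Step 21 (final hydrogenolysis with retention at C1). The risks are over-reduction (ArCH2OH to ArCH3, lactol to phthalide), slow cleavage of the secondary benzylic acetal and erosion of ee. The fallback sets out from 24 and replaces the auxiliary by resolution of the racemate. NaBH4 reduction of 24 gives rac-10-(benzyloxy)-4-hydroxy-5,11-bis(hydroxymethyl)-1-methoxy-8-methyl-1H-isobenzofuro[4,5-b][1,4]benzodioxepine-3,7-dione F7. Hydrogenolysis of the benzyl ether (H2, Pd/C, EtOAc), with no free lactol present, gives rac-4,10-dihydroxy-5,11-bis(hydroxymethyl)-1-methoxy-8-methyl-1H-isobenzofuro[4,5-b][1,4]benzodioxepine-3,7-dione F8. Mild acylal hydrolysis (aq. HCl/THF, 40 °C) gives racemic rac-1,4,10-trihydroxy-5,11-bis(hydroxymethyl)-8-methyl-1H-isobenzofuro[4,5-b][1,4]benzodioxepine-3,7-dione F9. Preparative chiral SFC at sub-ambient temperature (polysaccharide phase, CO2/MeCN) separates the enantiomers, and the (1S) fraction is 28.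

**Further compounds**
F1 | step 9 | rac-5-hydroxy-3-methoxy-2-benzofuran-1,4,7(3H)-trione | COC1OC(=O)C2=C1C(=O)C(O)=CC2=O
F2 | step 9 | rac-3-methoxy-5-(4-methoxybenzyloxy)-2-benzofuran-1,4,7(3H)-trione | COC1OC(=O)C2=C1C(=O)C(OCc3ccc(OC)cc3)=CC2=O
F3 | step 15 | rac-6-formyl-7-hydroxy-3-methoxy-5-(4-methoxybenzyloxy)-1-oxo-1,3-dihydro-2-benzofuran-4-yl acetate | COC1OC(=O)c2c(O)c(C=O)c(OCc3ccc(OC)cc3)c(OC(C)=O)c12
F4 | step 15 | rac-6-formyl-3-methoxy-5,7-bis(4-methoxybenzyloxy)-1-oxo-1,3-dihydro-2-benzofuran-4-yl acetate | COC1OC(=O)c2c(OCc3ccc(OC)cc3)c(C=O)c(OCc3ccc(OC)cc3)c(OC(C)=O)c12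
F5 | step 15 | rac-6-formyl-4-hydroxy-3-methoxy-5,7-bis(4-methoxybenzyloxy)phthalide | COC1OC(=O)c2c(OCc3ccc(OC)cc3)c(C=O)c(OCc3ccc(OC)cc3)c(O)c12
F6 | step 15 | rac-4-methoxybenzyl 4-(benzyloxy)-3-formyl-2-{[6-formyl-3-methoxy-5,7-bis(4-methoxybenzyloxy)-1-oxo-1,3-dihydro-2-benzofuran-4-yl]oxy}-6-methylbenzoate | COc1ccc(COC(=O)c2c(C)cc(OCc3ccccc3)c(C=O)c2Oc2c(OCc3ccc(OC)cc3)c(C=O)c(OCc3ccc(OC)cc3)c3c2C(OC)OC3=O)cc1
F7 | step 21 | rac-10-(benzyloxy)-4-hydroxy-5,11-bis(hydroxymethyl)-1-methoxy-8-methyl-1H-isobenzofuro[4,5-b][1,4]benzodioxepine-3,7-dione | Cc1cc(OCc4ccccc4)c(CO)c2c1C(=O)Oc1c(CO)c(O)c3c(c1O2)C(OC)OC3=O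
F8 | step 21 | rac-4,10-dihydroxy-5,11-bis(hydroxymethyl)-1-methoxy-8-methyl-1H-isobenzofuro[4,5-b][1,4]benzodioxepine-3,7-dione | Cc1cc(O)c(CO)c2c1C(=O)Oc1c(CO)c(O)c3c(c1O2)C(OC)OC3=O
F9 | step 21 | rac-1,4,10-trihydroxy-5,11-bis(hydroxymethyl)-8-methyl-1H-isobenzofuro[4,5-b][1,4]benzodioxepine-3,7-dione | Cc1cc(O)c(CO)c2c1C(=O)Oc1c(CO)c(O)c3c(c1O2)C(O)OC3=O
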